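**Plan**
1. Labels: ring A carries the methylene bridge on the carbon between its two hydroxyls, a methoxy group para to the bridge and an acetyl group between that methoxy group and one hydroxyl; ring B has the bridge on B1, OH on B2, CH3 on B3, OH on B4, acetyl on B5 and OMe on B6.
2. Retrosynthesis: both aryl–acetyl bonds are cut first (on ring A next to the methoxy group, on ring B at B5); ring B is then cut at B6–B1, B2–B3 and B5–B6 into a siloxyalkyne and a cyclobutenone; the alkyne is cut at the ring A–CH2 bond and at its alkynyl C–O bond, the cyclobutenone into ketene and 1-ethoxypropyne.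
3. Enabling feature: ring B is hexasubstituted, with oxygen on B2, B4 and B6 alternating with carbon on B1, B3 and B5. B6–B5–B4–B3 plus the methyl group therefore correspond to the four ring carbons of a 2-methyl-3-siloxycyclobutenone, and B1–B2 plus the bridge to a siloxyalkyne.
4. Forward: ring A is bought as 5-methoxyresorcinol and propargylated between its two protected oxygens; the four-membered ring comes from a ketene cycloaddition; ring B, the only ring built, arises in the benzannulation. O-methylation at B6, deprotection and a twofold Hoesch acetylation finish the route.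
5. Stereochemistry: the target has no stereocentre and no stereogenic double bond, so nothing has to be controlled.

Key step: step 8

Remark on the chemistry: the only stereocentre on the way is the quaternary carbon of the transient vinylcyclobutenone in step 8. It is racemic and disappears when the four-membered ring opens.

**Step 1**
Reactants: 1 5-methoxyresorcinol (5-methoxybenzene-1,3-diol)
Product: 2 1-methoxy-3,5-bis(methoxymethoxy)benzene
Conditions: NaH, MOMCl, DMF, 0 °C → rt
Reagents that add atoms: chloromethyl methyl ether (MOMCl), COCCl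
Why: Williamson-type O-alkylation of both phenoxides should give the bis-MOM ether, whose two acetal oxygens jointly direct the lithiation of step 2.

**Step 2**
Reactants: 2 1-methoxy-3,5-bis(methoxymethoxy)benzene; 3 3-bromo-1-(trimethylsilyl)prop-1-yne
Product: 6 trimethyl{3-[4-methoxy-2,6-bis(methoxymethoxy)phenyl]prop-1-yn-1-yl}silane, via aryllithium 4 (not isolated), via arylcopper 5 (not isolated)
Conditions: n-BuLi, THF, 0 °C; CuI, −30 °C; then 3, −30 °C → rt
Reagents that add atoms: none
Why: Directed ortho-metalation at the carbon flanked by both MOM ethers (the future bridge carbon of ring A), transmetalation to copper and SN2 coupling with the propargylic bromide should form the ring A–CH2 bond, the silyl cap blocking SN2′ attack and masking the acidic alkyne C–H.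

**Step 3**
Reactants: 6 trimethyl{3-[4-methoxy-2,6-bis(methoxymethoxy)phenyl]prop-1-yn-1-yl}silane
Product: 7 5-methoxy-1,3-bis(methoxymethoxy)-2-(prop-2-yn-1-yl)benzene
Conditions: K2CO3 (0.2 equiv), MeOH, rt
Reagents that add atoms: none
Why: Base-catalysed protodesilylation (methanolysis of the alkynyl C–Si bond) is mild enough that the skipped aryl–CH2–alkyne should not isomerise to the allene.

**Step 4**
Reactants: 7 5-methoxy-1,3-bis(methoxymethoxy)-2-(prop-2-yn-1-yl)benzene
Product: 10 {3-[4-methoxy-2,6-bis(methoxymethoxy)phenyl]prop-1-yn-1-yl}oxy(triisopropyl)silane, via lithium acetylide 8 (not isolated), via lithium ynolate 9 (not isolated)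
Conditions: n-BuLi, THF, −78 °C; t-BuOOLi (from t-BuOOH and LiN(SiMe3)2), −78 → 0 °C; TIPSOTf, −78 → 0 °C
Reagents that add atoms: tert-butyl hydroperoxide, CC(C)(C)OO; triisopropylsilyl trifluoromethanesulfonate (TIPSOTf), CC(C)[Si](C(C)C)(C(C)C)OS(=O)(=O)C(F)(F)F
Why: Electrophilic oxygenation of the lithium acetylide by lithium tert-butyl peroxide should give the ynolate, and O-silylation with the bulky silyl triflate then gives the siloxyalkyne, the standard entry to 1-siloxy-1-alkynes from terminal alkynes.

**Step 5**
Reactants: 11 1-ethoxyprop-1-yne; 12 acetyl chloride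
Product: 14 3-ethoxy-2-methylcyclobut-2-en-1-one, via ketene 13 (not isolated)
Conditions: Et3N, MeCN, 0 °C → rt, slow addition of 12
Reagents that add atoms: none
Why: Dehydrochlorination of acetyl chloride releases ketene, which should undergo [2+2] cycloaddition with the ynol ether, the methyl-bearing alkyne carbon bonding to the ketene carbonyl carbon.

**Step 6**
Reactants: 14 3-ethoxy-2-methylcyclobut-2-en-1-one
Product: 15 3-hydroxy-2-methylcyclobut-2-en-1-one (enol form of 2-methylcyclobutane-1,3-dione)
Conditions: 1 M HCl (aq), THF, 0 °C → rt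
Reagents that add atoms: water, O
Why: Acid-catalysed hydrolysis of the vinylogous ester (addition of water at the ethoxy-bearing ring carbon, loss of ethanol) should give the acidic enolised 1,3-dione.

**Step 7**
Reactants: 15 3-hydroxy-2-methylcyclobut-2-en-1-one
Product: 16 2-methyl-3-[(triisopropylsilyl)oxy]cyclobut-2-en-1-one
Conditions: TIPSCl, Et3N, CH2Cl2, 0 °C → rt
Reagents that add atoms: chlorotriisopropylsilane (TIPSCl), CC(C)[Si](Cl)(C(C)C)C(C)C
Why: The amine removes the acidic enol proton to give a diketonate delocalised over both oxygens and the methyl-bearing carbon, and O-silylation of this anion at either oxygen should give the same vinylogous silyl ester with the double bond on the methyl-bearing carbon.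

**Step 8**
Reactants: 10 {3-[4-methoxy-2,6-bis(methoxymethoxy)phenyl]prop-1-yn-1-yl}oxy(triisopropyl)silane; 16 2-methyl-3-[(triisopropylsilyl)oxy]cyclobut-2-en-1-one
Product: 21 2-{[4-methoxy-2,6-bis(methoxymethoxy)phenyl]methyl}-4-methyl-3,5-bis[(triisopropylsilyl)oxy]phenol, via vinylketene 17 (not isolated), via vinylcyclobutenone 18 (not isolated), via dienylketene 19 (not isolated), via cyclohexadienone 20 (not isolated)
Conditions: 10 (1.0 equiv), 16 (1.3 equiv), toluene (0.5 M), 80 °C then 110 °C, sealed tube, Ar
Reagents that add atoms: none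
Why: Heating opens 16 by 4π electrocyclic cleavage to the (2-siloxyvinyl)ketene 17, the electron-rich alkyne 10 adds across the ketene C=C bond in a [2+2] cycloaddition to give vinylcyclobutenone 18, a second 4π opening gives dienylketene 19, and 6π electrocyclisation to cyclohexadienone 20 followed by tautomerisation delivers phenol 21. The closest known reaction type is the Danheiser benzannulation of cyclobutenones with siloxyalkynes, which gives resorcinol monosilyl ethers; here the 3-siloxy group of the cyclobutenone supplies the third oxygen and hence the phloroglucinol pattern. Ring B, the only ring formed, closes by the thermal disrotatory 6π electrocyclic ring closure of 19 that makes B5–B6, after the [2+2] step has made B6–B1 and B2–B3. No stereocentre is created in 21; the quaternary centre of 18 is racemic and vanishes on ring opening, and because that opening is reversible the material should funnel through the isomer of 19 whose vinyl group faces the ketene. The selectivity required is the orientation of the [2+2] step, and it is secured by the polarisation of the siloxyalkyne, whose carbon remote from oxygen (the one bearing the ring A methylene) is nucleophilic and bonds to the ketene carbonyl carbon, placing the bridge on B1 between the new phenol and the siloxy group. All six substituents of ring B are thus fixed by connectivity, and the three oxygens emerge differentiated, with only the ketene-derived B6–OH free for the later methylation.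

**Step 9**
Reactants: 21 2-{[4-methoxy-2,6-bis(methoxymethoxy)phenyl]methyl}-4-methyl-3,5-bis[(triisopropylsilyl)oxy]phenol
Product: 22 1-methoxy-2-{[4-methoxy-2,6-bis(methoxymethoxy)phenyl]methyl}-4-methyl-3,5-bis[(triisopropylsilyl)oxy]benzene
Conditions: MeI, K2CO3, acetone, 50 °C
Reagents that add atoms: iodomethane, CI
Why: Williamson O-methylation of the only free phenol should fix the B6 methyl ether, the other two ring B oxygens being blocked as bulky silyl ethers.

**Step 10**
Reactants: 22 1-methoxy-2-{[4-methoxy-2,6-bis(methoxymethoxy)phenyl]methyl}-4-methyl-3,5-bis[(triisopropylsilyl)oxy]benzene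
Product: 23 5-methoxy-4-{[4-methoxy-2,6-bis(methoxymethoxy)phenyl]methyl}-2-methylbenzene-1,3-diol
Conditions: Bu4NF, AcOH, THF, 0 °C
Reagents that add atoms: none
Why: Fluoride-mediated desilylation should cleave both aryl silyl ethers while the acetic acid buffer keeps the electron-rich phenoxides protonated and the MOM ethers stay untouched.

**Step 11**
Reactants: 23 5-methoxy-4-{[4-methoxy-2,6-bis(methoxymethoxy)phenyl]methyl}-2-methylbenzene-1,3-diol
Product: 24 4-[(2,6-dihydroxy-4-methoxyphenyl)methyl]-5-methoxy-2-methylbenzene-1,3-diol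
Conditions: HCl (cat.), MeOH, rt → 40 °C
Reagents that add atoms: none
Why: Acid-catalysed transacetalisation should remove both MOM groups, the solvent methanol capturing the CH2 unit as dimethoxymethane before it can alkylate the electron-rich rings.

**Step 12**
Reactants: 24 4-[(2,6-dihydroxy-4-methoxyphenyl)methyl]-5-methoxy-2-methylbenzene-1,3-diol
Product: 26 1-{5-[(3-acetyl-2,6-dihydroxy-4-methoxyphenyl)methyl]-2,4-dihydroxy-6-methoxy-3-methylphenyl}ethan-1-one (CNP0360110.0), via bis(ketimine) dihydrochloride 25 (not isolated)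
Conditions: MeCN, ZnCl2, HCl (g), Et2O, 0 °C; then H2O, 90 °C
Reagents that add atoms: acetonitrile, CC#N; water, O
Why: In this Hoesch acylation ring B can react only at B5 and ring A only at one of its two equivalent free positions, each lying between a hydroxyl and the methoxy group, and each ketiminium deactivates its ring against a second attack, so hydrolysis should give the diacetyl target.

**Compound list**
1 | 5-methoxyresorcinol (5-methoxybenzene-1,3-diol) | COc1cc(O)cc(O)c1 | starting material
2 | 1-methoxy-3,5-bis(methoxymethoxy)benzene | COCOc1cc(OC)cc(OCOC)c1 | intermediate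
3 | 3-bromo-1-(trimethylsilyl)prop-1-yne | C[Si](C)(C)C#CCBr | starting material
4 | [4-methoxy-2,6-bis(methoxymethoxy)phenyl]lithium (aryllithium; not isolated) | [Li]c1c(OCOC)cc(OC)cc1OCOC | intermediate
5 | [4-methoxy-2,6-bis(methoxymethoxy)phenyl]copper (arylcopper; not isolated) | [Cu]c1c(OCOC)cc(OC)cc1OCOC | intermediate
6 | trimethyl{3-[4-methoxy-2,6-bis(methoxymethoxy)phenyl]prop-1-yn-1-yl}silane | COCOc1cc(OC)cc(OCOC)c1CC#C[Si](C)(C)C | intermediate
7 | 5-methoxy-1,3-bis(methoxymethoxy)-2-(prop-2-yn-1-yl)benzene | COCOc1cc(OC)cc(OCOC)c1CC#C | intermediate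
8 | {3-[4-methoxy-2,6-bis(methoxymethoxy)phenyl]prop-1-yn-1-yl}lithium (lithium acetylide; not isolated) | [Li]C#CCc1c(OCOC)cc(OC)cc1OCOC | intermediate
9 | lithium 3-[4-methoxy-2,6-bis(methoxymethoxy)phenyl]prop-1-yn-1-olate (lithium ynolate; not isolated) | [Li+].[O-]C#CCc1c(OCOC)cc(OC)cc1OCOC | intermediate
10 | {3-[4-methoxy-2,6-bis(methoxymethoxy)phenyl]prop-1-yn-1-yl}oxy(triisopropyl)silane | COCOc1cc(OC)cc(OCOC)c1CC#CO[Si](C(C)C)(C(C)C)C(C)C | intermediate
11 | 1-ethoxyprop-1-yne | CCOC#CC | starting material
12 | acetyl chloride | CC(Cl)=O | starting material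
13 | ketene (ethenone; not isolated) | C=C=O | intermediate
14 | 3-ethoxy-2-methylcyclobut-2-en-1-one | CCOC1=C(C)C(=O)C1 | intermediate
15 | 3-hydroxy-2-methylcyclobut-2-en-1-one | CC1=C(O)CC1=O | intermediate
16 | 2-methyl-3-[(triisopropylsilyl)oxy]cyclobut-2-en-1-one | CC1=C(O[Si](C(C)C)(C(C)C)C(C)C)CC1=O | intermediate
17 | 2-methyl-3-[(triisopropylsilyl)oxy]buta-1,3-dien-1-one (vinylketene; not isolated) | C=C(O[Si](C(C)C)(C(C)C)C(C)C)C(C)=C=O | intermediate
18 | 2-{[4-methoxy-2,6-bis(methoxymethoxy)phenyl]methyl}-4-methyl-3-[(triisopropylsilyl)oxy]-4-{1-[(triisopropylsilyl)oxy]ethenyl}cyclobut-2-en-1-one (racemic; not isolated) | O=C1C(Cc2c(OCOC)cc(OC)cc2OCOC)=C(O[Si](C(C)C)(C(C)C)C(C)C)C1(C)C(=C)O[Si](C(C)C)(C(C)C)C(C)C | intermediate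
19 | (3E)-2-{[4-methoxy-2,6-bis(methoxymethoxy)phenyl]methyl}-4-methyl-3,5-bis[(triisopropylsilyl)oxy]hexa-1,3,5-trien-1-one (dienylketene; not isolated) | O=C=C(Cc1c(OCOC)cc(OC)cc1OCOC)/C(O[Si](C(C)C)(C(C)C)C(C)C)=C(/C)C(=C)O[Si](C(C)C)(C(C)C)C(C)C | intermediate
20 | 2-{[4-methoxy-2,6-bis(methoxymethoxy)phenyl]methyl}-4-methyl-3,5-bis[(triisopropylsilyl)oxy]cyclohexa-2,4-dien-1-one (not isolated) | O=C1CC(O[Si](C(C)C)(C(C)C)C(C)C)=C(C)C(O[Si](C(C)C)(C(C)C)C(C)C)=C1Cc1c(OCOC)cc(OC)cc1OCOC | intermediate
21 | 2-{[4-methoxy-2,6-bis(methoxymethoxy)phenyl]methyl}-4-methyl-3,5-bis[(triisopropylsilyl)oxy]phenol | COCOc1cc(OC)cc(OCOC)c1Cc1c(O)cc(O[Si](C(C)C)(C(C)C)C(C)C)c(C)c1O[Si](C(C)C)(C(C)C)C(C)C | intermediate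
22 | 1-methoxy-2-{[4-methoxy-2,6-bis(methoxymethoxy)phenyl]methyl}-4-methyl-3,5-bis[(triisopropylsilyl)oxy]benzene | COCOc1cc(OC)cc(OCOC)c1Cc1c(OC)cc(O[Si](C(C)C)(C(C)C)C(C)C)c(C)c1O[Si](C(C)C)(C(C)C)C(C)C | intermediate
23 | 5-methoxy-4-{[4-methoxy-2,6-bis(methoxymethoxy)phenyl]methyl}-2-methylbenzene-1,3-diol | COCOc1cc(OC)cc(OCOC)c1Cc1c(OC)cc(O)c(C)c1O | intermediate
24 | 4-[(2,6-dihydroxy-4-methoxyphenyl)methyl]-5-methoxy-2-methylbenzene-1,3-diol | COc1cc(O)c(Cc2c(OC)cc(O)c(C)c2O)c(O)c1 | intermediate
25 | 4-[(3-ethanimidoyl-2,6-dihydroxy-4-methoxyphenyl)methyl]-6-ethanimidoyl-5-methoxy-2-methylbenzene-1,3-diol dihydrochloride (not isolated) | COc1cc(O)c(Cc2c(O)c(C)c(O)c(C(C)=N)c2OC)c(O)c1C(C)=N.Cl.Cl | intermediate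
26 | 1-{5-[(3-acetyl-2,6-dihydroxy-4-methoxyphenyl)methyl]-2,4-dihydroxy-6-methoxy-3-methylphenyl}ethan-1-one | COc1cc(O)c(Cc2c(O)c(C)c(O)c(C(C)=O)c2OC)c(O)c1C(C)=O | target

**Step count and risks**
Total: 12 steps. Longest linear sequence: 9 steps (steps 1–4, then 8–12); the cyclobutenone branch (steps 5–7) joins at step 8.

Steps most likely to fail:

Step 8. The vinylogous silyl ester in 16 stabilises the four-membered ring, so its 4π opening may be slower than thermal decomposition of the siloxyalkyne. The vinylketene may also acylate the product phenol instead of being trapped by the alkyne. The fallback gives up the annulation and joins ring A to a preformed ring B. It sets out from 2: the aryllithium 4, made as in step 2, is quenched with DMF to give 4-methoxy-2,6-bis(methoxymethoxy)benzaldehyde F1, and NaBH4 in MeOH reduces this to [4-methoxy-2,6-bis(methoxymethoxy)phenyl]methanol F2. A second portion of 4 is quenched with iodomethane to give 5-methoxy-1,3-bis(methoxymethoxy)-2-methylbenzene F3, whose MOM groups are removed with HCl in MeOH to give 5-methoxy-2-methylbenzene-1,3-diol F4. The very easily ionised benzylic alcohol F2 is then used in a Friedel–Crafts benzylation of an excess of F4, in hexafluoroisopropanol at rt or with catalytic camphorsulfonic acid in CH2Cl2 at 0 °C. The two open positions of F4 are equivalent, so the product should be 23, where the route is rejoined before step 11.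

Step 12. Under HCl and ZnCl2 the electron-rich diarylmethane may be protonated at an ipso carbon, which would cleave and scramble the methylene bridge, and ring A may be acylated a second time. The fallback replaces electrophilic acylation by anionic acylation. It sets out from 23, which is protected with MOMCl and NaH in DMF to give 1-methoxy-2-{[4-methoxy-2,6-bis(methoxymethoxy)phenyl]methyl}-3,5-bis(methoxymethoxy)-4-methylbenzene F5. Twofold directed ortho-lithiation (n-BuLi, TMEDA, THF, 0 °C), each time between an OMOM and an OMe group, gives the dilithio species {3-[(3-lithio-4-methoxy-2,6-bis(methoxymethoxy)phenyl)methyl]-2-methoxy-4,6-bis(methoxymethoxy)-5-methylphenyl}lithium F6. Acylation with N-methoxy-N-methylacetamide at −78 °C → rt gives 1-(3-{[3-acetyl-4-methoxy-2,6-bis(methoxymethoxy)phenyl]methyl}-2-methoxy-4,6-bis(methoxymethoxy)-5-methylphenyl)ethan-1-one F7. HCl in MeOH then removes the four MOM groups, and the fallback arrives at 26.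

Step 5. Ketene generated in the flask may dimerise or oligomerise faster than it is captured by the ynol ether, and the small product may be lost on isolation. The fallback uses a ketene that does not suffer from this and adds a reduction. It sets out from 11, which is treated with trichloroacetyl chloride and Zn–Cu couple in Et2O; the dichloroketene F8 formed in the flask should add in the same orientation to give 4,4-dichloro-3-ethoxy-2-methylcyclobut-2-en-1-one F9. Reductive dechlorination with Zn, AcOH and TMEDA in EtOH at 0 °C gives 14, where the route is rejoined before step 6.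

**Further compounds**
F1 | step 8 | 4-methoxy-2,6-bis(methoxymethoxy)benzaldehyde | COCOc1cc(OC)cc(OCOC)c1C=O
F2 | step 8 | [4-methoxy-2,6-bis(methoxymethoxy)phenyl]methanol | COCOc1cc(OC)cc(OCOC)c1CO
F3 | step 8 | 5-methoxy-1,3-bis(methoxymethoxy)-2-methylbenzene | COCOc1cc(OC)cc(OCOC)c1C
F4 | step 8 | 5-methoxy-2-methylbenzene-1,3-diol | COc1cc(O)c(C)c(O)c1
F5 | step 12 | 1-methoxy-2-{[4-methoxy-2,6-bis(methoxymethoxy)phenyl]methyl}-3,5-bis(methoxymethoxy)-4-methylbenzene | COCOc1cc(OC)cc(OCOC)c1Cc1c(OC)cc(OCOC)c(C)c1OCOC
F6 | step 12 | {3-[(3-lithio-4-methoxy-2,6-bis(methoxymethoxy)phenyl)methyl]-2-methoxy-4,6-bis(methoxymethoxy)-5-methylphenyl}lithium | COCOc1cc(OC)c([Li])c(OCOC)c1Cc1c(OC)c([Li])c(OCOC)c(C)c1OCOC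
F7 | step 12 | 1-(3-{[3-acetyl-4-methoxy-2,6-bis(methoxymethoxy)phenyl]methyl}-2-methoxy-4,6-bis(methoxymethoxy)-5-methylphenyl)ethan-1-one | COCOc1cc(OC)c(C(C)=O)c(OCOC)c1Cc1c(OC)c(C(C)=O)c(OCOC)c(C)c1OCOC
F8 | step 5 | dichloroketene (2,2-dichloroethen-1-one) | ClC(Cl)=C=O
F9 | step 5 | 4,4-dichloro-3-ethoxy-2-methylcyclobut-2-en-1-one | CCOC1=C(C)C(=O)C1(Cl)Cl
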